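**The two times.** Time splits this question. At 30 h the earlier runs nearly speak for themselves, but at 5.0 min there is no reading, the earliest being 1.33 h in delta.

| setting | delta | beta | eta | flask |
|---|---|---|---|---|
| substrate | 0.050 M | 0.050 M | 0.025 M | 0.050 M |
| catalyst | 0.25 mM | 0.38 mM | 0.50 mM | 0.50 mM |
| remark | run made earlier | run made earlier | run made earlier |  |
| time |  |  |  | 30 h |

- delta (time / h: target / %, isomer of the product A / %): 1.33: 4.3, 44.6; 3.00: 6.7, 75.4; 8.00: 11.1, 90.7; 20.0: 8.4, 90.6
- beta (time / h: target / %, isomer of the product A / %): 5.00: 12.8, 87.8; 10.0: 12.3, 88.3; 15.0: 11.6, 89.7; 20.0: 10.4, 87.8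
- eta (time / h: target / %, isomer of the product A / %): 2.50: 10.5, 78.1; 6.00: 11.6, 85.7; 12.0: 11.9, 86.2; 20.0: 12.8, 85.9

(scatter of a reading: 1 percentage point)

1. ratio of target to isomer of the product A at 5.0 min
2. ratio of target to isomer of the product A at 30 h
3. which of target and isomer of the product A there is more of at 30 h



**What matters.** Take the early ratio's inputs in turn. Clock time enters inversely, and delta's end ratio enters in proportion: its late readings give 0.122 and 0.0927, pooled 0.108. Catalyst matters less if a higher end ratio comes with a shorter delay; eta's late ratio is 0.141, but I assume that trade, unproved. The delay of the isomer also enters in proportion, and it rests on delta's two rising readings and its plateau, so it is the number to distrust.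

**The delay.** Delta's isomer climbs towards 90.6% of the charge at 0.662 h⁻¹. Traced back, that climb starts at 0.307 h, not at zero: a read lag, or induction period. If the isomer's rate rises from zero across that lag while target forms from the start, integrating gives isomer growing with time squared and target with time. Their ratio is then a fixed time over clock time. That time comes to 3.96 min: it is the crossing time, when the two are level, and it is twice the end ratio times the lag. My reckoning for 5.0 min is therefore 0.791. For 30 h I take eta's 0.141, with isomer ahead.

**The forecast.** It gives 0.12 and 0.125, with isomer of the product A leading, reading that “the two products seem to form in parallel”. Its early ratio is lower than mine.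

**The result.** The flask gives 0.886 at 5.0 min and 0.140 at 30 h, with isomer of the product A ahead.

    catalyst + other conformer → catalyst + isomer of the product A (k = 5800 M⁻¹ h⁻¹)
    substrate + catalyst → catalyst + target (k = 330 M⁻¹ h⁻¹)
    substrate ⇌ other conformer (K = 1.00, k = 1.70 h⁻¹)
    target + catalyst ⇌ isomer of the product B + catalyst, rate k4*[catalyst]*[target] forward; the back reaction follows from the equilibrium constant (K = 0.100, k = 150 M⁻¹ h⁻¹)

**The neighbour.** Target and isomer in the flask stand level at 4.38 min, later than my 3.96 min. Carry that crossing to the neighbouring flask, charged with less catalyst, 3.0 × 10⁻⁴ M: crossing over clock time gives 0.876 at 5.0 min. The neighbouring flask stands at 0.861 then, and ends at 0.105 at 30 h.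

(All runs were generated by integration for substances that don't exist.)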